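**Retrosynthetic overview**
1. The target comes from its 2-O-methyl ether. The last step removes the one methyl group next to the depside carbonyl by chelation-controlled cleavage with BCl3.
2. Key disconnection: the depside C(acyl)–O(aryl) ester bond. This gives 3-chloro-2,4-dimethoxy-6-propylbenzoic acid (A ring, used as its acid chloride) and unprotected 2,4-dihydroxy-6-propylbenzoic acid (B ring, masked in the flask as a phenylboronate).
3. The A-ring acid comes from the aryl bromide (Br/Li exchange, CO2). The bromide comes from symmetric 2-chloro-1,3-dimethoxy-5-propylbenzene, and that from 1,3-dimethoxy-5-propylbenzene by directed ortho-lithiation and Cl+ quench, which fixes the chlorine position.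
4. Ring order: no carbocycle is built, and both benzene rings are bought. The only ring made is a transient 1,3,2-dioxaborinone on the B ring, formed and hydrolysed within the coupling step.

Assumption: the target SMILES has no stereocentre or stereoaxis, so the compound is achiral and no enantiocontrol is needed; 1,3-dimethoxy-5-propylbenzene and 2,4-dihydroxy-6-propylbenzoic acid are taken as catalogue chemicals.

**Step 1**
Reactants: 1 1,3-dimethoxy-5-propylbenzene
Product: 3 2-chloro-1,3-dimethoxy-5-propylbenzene, via aryllithium 2 (not isolated)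
Conditions: n-BuLi (1.15 equiv), THF, 0 °C → rt, 2 h; C2Cl6 (1.2 equiv), THF, −78 °C → rt
Reagents that add atoms: hexachloroethane, ClC(Cl)(Cl)C(Cl)(Cl)Cl
Why: Directed ortho-metalation: the C2–H flanked by both methoxy groups is the most acidic and doubly coordinated site, so n-BuLi gives only aryllithium 2, which takes Cl+ from hexachloroethane (halogenophilic attack, then loss of LiCl and C2Cl4) and places chlorine between the two oxygens without isomers; no stereocentre is formed.

**Step 2**
Reactants: 3 2-chloro-1,3-dimethoxy-5-propylbenzene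
Product: 4 2-bromo-4-chloro-3,5-dimethoxy-1-propylbenzene
Conditions: NBS (1.0 equiv), MeCN, 0 °C → rt, dark
Reagents that add atoms: N-bromosuccinimide (NBS), O=C1CCC(=O)N1Br
Why: Electrophilic aromatic bromination (SEAr): the two free ring positions of symmetric 3 are equivalent and each is ortho/para to the methoxy groups, so one equivalent of NBS in polar MeCN can give only one monobromide and benzylic bromination is suppressed.

**Step 3**
Reactants: 4 2-bromo-4-chloro-3,5-dimethoxy-1-propylbenzene
Product: 7 3-chloro-2,4-dimethoxy-6-propylbenzoic acid, via aryllithium 5 (not isolated), via lithium carboxylate 6 (not isolated)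
Conditions: n-BuLi (1.05 equiv), THF, −78 °C, 20 min; dry CO2, −78 °C → rt; 1 M HCl
Reagents that add atoms: carbon dioxide, O=C=O
Why: Bromine–lithium exchange followed by carboxylation: Br/Li exchange at −78 °C is far faster than attack on the aryl chloride or benzylic deprotonation, lithium sits meta to chlorine so no aryne can form, and CO2 traps 5 as carboxylate 6, which HCl protonates.

**Step 4**
Reactants: 7 3-chloro-2,4-dimethoxy-6-propylbenzoic acid; 8 2,4-dihydroxy-6-propylbenzoic acid (divaric acid)
Product: 12 4-[(3-chloro-2,4-dimethoxy-6-propylbenzoyl)oxy]-2-hydroxy-6-propylbenzoic acid, via acid chloride 9 (not isolated), via boronate-masked divaric acid 10 (not isolated), via boronate-masked depside 11 (not isolated)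
Conditions: (a) 8, PhB(OH)2 (1.0 equiv), 4 Å MS, CH2Cl2–THF 4:1, rt, 2 h; (b) 7, (COCl)2 (1.3 equiv), DMF (cat.), CH2Cl2, 0 °C → rt, evaporate; (c) 9 added to 10, Et3N (2.0 equiv), DMAP (10 mol %), 0 °C → rt, 6 h; (d) H2O–THF, rt, 15 min, then NaHCO3 extraction and acidification
Reagents that add atoms: none
Why: Proposed new method: boronate-masked depside coupling, in which phenylboronic acid condenses reversibly with the 2-OH/CO2H pair of unprotected 8 to give the six-membered acyloxyboronate 10, tying up the carboxyl and the chelated phenol and acidifying the remote 4-OH, so that Et3N/DMAP-mediated O-acylation by the hindered but readily ionising aroyl chloride 9 can form the C(acyl)–O(aryl) depside bond only at O-4 (the carbonyl of 10 is shielded by the propyl group and deactivated by the para phenoxide and by amine coordination at boron), after which water cleaves the B–O bonds of 11 within minutes; the closest known reaction types are transient boronic-ester protection of diols in site-selective carbohydrate acylation, acyloxyboron formation in boronic-acid-catalysed amidation and Einhorn/Schotten–Baumann acylation of phenols, none of which has been shown on a free salicylic-acid unit for depside formation.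

**Step 5**
Reactants: 12 4-[(3-chloro-2,4-dimethoxy-6-propylbenzoyl)oxy]-2-hydroxy-6-propylbenzoic acid
Product: 14 3-chlorodivaricatic acid = 4-[(3-chloro-2-hydroxy-4-methoxy-6-propylbenzoyl)oxy]-2-hydroxy-6-propylbenzoic acid, via bis-boron chelate 13 (not isolated)
Conditions: BCl3 (1 M in CH2Cl2, 4 equiv), CH2Cl2, −40 → 0 °C, 1 h; ice/1 M HCl
Reagents that add atoms: none
Why: Chelation-controlled BCl3 aryl methyl ether cleavage: boron bridges the depside carbonyl and the doubly ortho-flanked 2-OMe and chloride removes that methyl as MeCl, while the unchelated 4-OMe, the aryl ester and Ar–Cl are inert at or below 0 °C and the B-ring salicylic acid is only held as a chloroboron chelate that hydrolyses on work-up; no stereocentre is involved.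

**Compound list**
1 | 1,3-dimethoxy-5-propylbenzene | CCCc1cc(OC)cc(OC)c1 | starting material
2 | (2,6-dimethoxy-4-propylphenyl)lithium | CCCc1cc(OC)c([Li])c(OC)c1 | intermediate
3 | 2-chloro-1,3-dimethoxy-5-propylbenzene | CCCc1cc(OC)c(Cl)c(OC)c1 | intermediate
4 | 2-bromo-4-chloro-3,5-dimethoxy-1-propylbenzene | CCCc1cc(OC)c(Cl)c(OC)c1Br | intermediate
5 | (3-chloro-2,4-dimethoxy-6-propylphenyl)lithium | CCCc1cc(OC)c(Cl)c(OC)c1[Li] | intermediate
6 | lithium 3-chloro-2,4-dimethoxy-6-propylbenzoate | CCCc1cc(OC)c(Cl)c(OC)c1C(=O)[O-].[Li+] | intermediate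
7 | 3-chloro-2,4-dimethoxy-6-propylbenzoic acid | CCCc1cc(OC)c(Cl)c(OC)c1C(=O)O | intermediate
8 | 2,4-dihydroxy-6-propylbenzoic acid (divaric acid) | CCCc1cc(O)cc(O)c1C(=O)O | starting material
9 | 3-chloro-2,4-dimethoxy-6-propylbenzoyl chloride | CCCc1cc(OC)c(Cl)c(OC)c1C(=O)Cl | intermediate
10 | 7-hydroxy-2-phenyl-5-propyl-4H-1,3,2-benzodioxaborinin-4-one | CCCc1cc(O)cc2OB(c3ccccc3)OC(=O)c12 | intermediate
11 | 4-oxo-2-phenyl-5-propyl-4H-1,3,2-benzodioxaborinin-7-yl 3-chloro-2,4-dimethoxy-6-propylbenzoate | CCCc1cc(OC(=O)c2c(CCC)cc(OC)c(Cl)c2OC)cc3OB(c4ccccc4)OC(=O)c13 | intermediate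
12 | 4-[(3-chloro-2,4-dimethoxy-6-propylbenzoyl)oxy]-2-hydroxy-6-propylbenzoic acid | CCCc1cc(OC(=O)c2c(CCC)cc(OC)c(Cl)c2OC)cc(O)c1C(=O)O | intermediate
13 | 2-chloro-4-oxo-5-propyl-4H-1,3,2-benzodioxaborinin-7-yl 3-chloro-2-(dichloroboryloxy)-4-methoxy-6-propylbenzoate | CCCc1cc(OC(=O)c2c(CCC)cc(OC)c(Cl)c2OB(Cl)Cl)cc3OB(Cl)OC(=O)c13 | intermediate
14 | 3-chlorodivaricatic acid (achiral) | CCCc1cc(OC(=O)c2c(CCC)cc(OC)c(Cl)c2O)cc(O)c1C(=O)O | target

**Step count**
Total step count: 5.
Longest linear sequence: 5 (1 → 3 → 4 → 7 → 12 → 14). Compound 8 enters at step 4.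

**Steps most likely to fail**

(i) Step 4, the proposed new step.
- Risks: masking may be incomplete. The acyloxyboronate carbonyl of 10 may itself be acylating, which would give B–B self-esters. Acylation by the hindered chloride 9 may be slow.
- Fallback (known chemistry only): it sets out from 7 and 8 and comes back to the route at 12. The carboxylate of 8 is alkylated with BnBr/KHCO3 in DMF to give benzyl 2,4-dihydroxy-6-propylbenzoate F1, whose chelated 2-OH is unreactive. Compounds 7 and F1 are condensed with trifluoroacetic anhydride in toluene at rt (mixed-anhydride/acylium esterification, the standard depside coupling). This gives benzyl 4-[(3-chloro-2,4-dimethoxy-6-propylbenzoyl)oxy]-2-hydroxy-6-propylbenzoate F2. A short neutral hydrogenolysis (H2 1 atm, 10% Pd/C, EtOAc, no base) removes the benzyl group, leaves Ar–Cl intact and delivers 12.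

(ii) Step 5.
- Risks: on the full depside, BCl3 could cleave the 4-OMe group as well, attack the aryl ester, or promote decarboxylation of the B ring.
- Fallback: it moves the demethylation ahead of the coupling. It sets out from 7 and comes back at 14. BCl3 (CH2Cl2, −20 → 0 °C) on the simple acid 7 gives 3-chloro-2-hydroxy-4-methoxy-6-propylbenzoic acid F3. This acid is condensed (DCC, toluene, rt) with benzyl 2,4-dihydroxy-6-propylbenzoate F1, made from 8 as described under (i). The product is benzyl 4-[(3-chloro-2-hydroxy-4-methoxy-6-propylbenzoyl)oxy]-2-hydroxy-6-propylbenzoate F4. Hydrogenolysis (H2, Pd/C, EtOAc) then gives 14.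

(iii) Step 3.
- Risks: the doubly flanked aryllithium 5 may be protonated or butylated before CO2 reaches it.
- Fallback: it replaces organometallic carboxylation by electrophilic formylation and oxidation. It sets out from 3, so step 2 is also skipped, and comes back at 7. Rieche formylation (Cl2CHOMe, TiCl4, CH2Cl2, 0 °C) of symmetric 3 gives the single aldehyde 3-chloro-2,4-dimethoxy-6-propylbenzaldehyde F5. Pinnick oxidation (NaClO2, NaH2PO4, 2-methyl-2-butene, t-BuOH–H2O) converts it to 7, with the scavenger protecting the free ring position from HOCl.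

**Further compounds**
F1 | step 4 | benzyl 2,4-dihydroxy-6-propylbenzoate | CCCc1cc(O)cc(O)c1C(=O)OCc2ccccc2
F2 | step 4 | benzyl 4-[(3-chloro-2,4-dimethoxy-6-propylbenzoyl)oxy]-2-hydroxy-6-propylbenzoate | CCCc1cc(OC(=O)c2c(CCC)cc(OC)c(Cl)c2OC)cc(O)c1C(=O)OCc3ccccc3
F3 | step 5 | 3-chloro-2-hydroxy-4-methoxy-6-propylbenzoic acid | CCCc1cc(OC)c(Cl)c(O)c1C(=O)O
F4 | step 5 | benzyl 4-[(3-chloro-2-hydroxy-4-methoxy-6-propylbenzoyl)oxy]-2-hydroxy-6-propylbenzoate | CCCc1cc(OC(=O)c2c(CCC)cc(OC)c(Cl)c2O)cc(O)c1C(=O)OCc3ccccc3
F5 | step 3 | 3-chloro-2,4-dimethoxy-6-propylbenzaldehyde | CCCc1cc(OC)c(Cl)c(OC)c1C=O
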